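**Plan**

- Retrosynthesis first masks the C3 phenol as a benzyl ether, then cuts the benzene ring at C3–C4 and C1–C6. This gives a C1–C2–C3 fragment that already carries C7 and both oxygens, and a bare C4–C5–C6 malonaldehyde unit.
- The feature that allows this: on the ring C1–C6, the ester carbon C7, the C2 oxygen and the C3 oxygen sit on three adjacent carbons, while C4, C5 and C6 bear only hydrogen. This is the ester carbon, ketone oxygen and C4 oxygen of a 4-alkoxyacetoacetate.
- The three-carbon nucleophile is the 1,3-bis(trimethylsilyloxy)diene of docosyl 4-(benzyloxy)acetoacetate. The three-carbon electrophile is 1,1,3,3-tetramethoxypropane.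
- Forward order: the C22 chain is joined first by ester exchange, two silylations follow, the only ring (the benzene) is closed in one [3+3] cyclocondensation, and hydrogenolysis ends the route.
- Stereochemistry: there is none to set. The sp3 centres and enol ether geometries along the way are transient and vanish on aromatisation.

Key step: step 4

Assumption: the target has no stereocentre and no stereogenic double bond, so the given SMILES is met without stereocontrol; the silyl enol ethers are expected as mixtures of geometric isomers, drawn unspecified, and LDA is taken as the commercial solution.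

Ring numbering used throughout: C1 bears the ester carbon C7, and C2 and C3 bear the hydroxyls.

**Step 1**
Reactants: 1 ethyl 4-(benzyloxy)-3-oxobutanoate; 2 1-docosanol
Product: 3 docosyl 4-(benzyloxy)-3-oxobutanoate
Conditions: 1 (1.3 equiv), 2 (1.0 equiv), DMAP (0.2 equiv), toluene, reflux, EtOH removed (4 Å MS in a Soxhlet thimble)
Reagents that add atoms: none
Why: DMAP-catalysed transesterification of a β-keto ester, which exchanges readily through its enol/acylketene manifold, should be driven to 3 by removal of ethanol without touching the benzyl ether.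

**Step 2**
Reactants: 3 docosyl 4-(benzyloxy)-3-oxobutanoate
Product: 4 docosyl 4-(benzyloxy)-3-(trimethylsilyloxy)but-2-enoate (mixture of geometric isomers, used crude)
Conditions: TMSCl (1.5 equiv), Et3N (1.5 equiv), toluene, 20 °C; filtration under argon, concentration
Reagents that add atoms: chlorotrimethylsilane, C[Si](C)(C)Cl
Why: Soft enolisation and O-silylation of the β-keto ester at the doubly activated C2 position is the standard first stage of 1,3-bis(silyloxy)diene preparation and should give the β-silyloxy enoate cleanly.

**Step 3**
Reactants: 4 docosyl 4-(benzyloxy)-3-(trimethylsilyloxy)but-2-enoate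
Product: 5 4-(benzyloxy)-1-(docosyloxy)-1,3-bis(trimethylsilyloxy)buta-1,3-diene (geometry unspecified, used crude)
Conditions: LDA (1.2 equiv), THF, −78 °C; then TMSCl (1.3 equiv), −78 → 20 °C; hexane trituration, filtration under argon, concentration
Reagents that add atoms: chlorotrimethylsilane, C[Si](C)(C)Cl
Why: Kinetic γ-deprotonation of the vinylogous ester by LDA gives the extended ester enolate, which TMSCl traps on oxygen (silyl ketene acetal formation), the standard second stage of bis(silyloxy)diene synthesis.

**Step 4**
Reactants: 5 4-(benzyloxy)-1-(docosyloxy)-1,3-bis(trimethylsilyloxy)buta-1,3-diene; 6 1,1,3,3-tetramethoxypropane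
Product: 9 docosyl 3-(benzyloxy)-2-hydroxybenzoate, via open-chain silyl enol ether adduct 7 (not isolated), via dimethoxycyclohexanone ester 8 (not isolated)
Conditions: 6 (1.1 equiv), TMSOTf (0.1 equiv), CH2Cl2 (dilute), −78 → 20 °C; 10% aq. HCl work-up
Reagents that add atoms: none
Why: Catalytic TMSOTf ionises one acetal of 6 to a methoxy-oxocarbenium ion, which the terminal (γ) carbon of diene 5 attacks in a vinylogous Mukaiyama addition, forming the C3–C4 bond and leaving the β-keto ester silyl enol ether 7. Ionisation of the second acetal lets the central carbon of that enol ether close the ring by a 6-(enolendo)-exo-trig Mukaiyama cyclisation (C1–C6 bond) to cyclohexanone 8, and two acid-promoted β-eliminations of methanol followed by enolisation give the aromatic salicylate 9. The closest known reaction type is the formal [3+3] cyclocondensation of 1,3-bis(silyloxy)-1,3-dienes with 1,1,3,3-tetramethoxypropane to give salicylates. No stereocentre remains in 9, since the sp3 centres of 7 and 8 are erased on aromatisation. The selectivity needed is ring closure over oligomerisation, secured by the intramolecular six-membered second C–C bond formation under dilute, low-temperature conditions; regiochemistry cannot go astray because 6 is constitutionally symmetric and the ester/O/O pattern is fixed in 5.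

**Step 5**
Reactants: 9 docosyl 3-(benzyloxy)-2-hydroxybenzoate
Product: 10 Gentiside J (docosyl 2,3-dihydroxybenzoate)
Conditions: H2 (1 atm), 10% Pd/C, EtOAc–THF (1:1), 20 °C; filtration and concentration under argon
Reagents that add atoms: none
Why: Catalytic hydrogenolysis of the benzyl aryl ether should free the C3 phenol under neutral conditions that leave the saturated docosyl ester and the arene intact.

**Compound list**

1 | ethyl 4-(benzyloxy)-3-oxobutanoate | CCOC(=O)CC(=O)COCc1ccccc1 | starting material
2 | 1-docosanol | CCCCCCCCCCCCCCCCCCCCCCO | starting material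
3 | docosyl 4-(benzyloxy)-3-oxobutanoate | CCCCCCCCCCCCCCCCCCCCCCOC(=O)CC(=O)COCc1ccccc1 | intermediate
4 | docosyl 4-(benzyloxy)-3-(trimethylsilyloxy)but-2-enoate (geometric mixture) | CCCCCCCCCCCCCCCCCCCCCCOC(=O)C=C(O[Si](C)(C)C)COCc1ccccc1 | intermediate
5 | 4-(benzyloxy)-1-(docosyloxy)-1,3-bis(trimethylsilyloxy)buta-1,3-diene (geometry unspecified) | CCCCCCCCCCCCCCCCCCCCCCOC(O[Si](C)(C)C)=CC(O[Si](C)(C)C)=COCc1ccccc1 | intermediate
6 | 1,1,3,3-tetramethoxypropane | COC(OC)CC(OC)OC | starting material
7 | docosyl 4-(benzyloxy)-5,7,7-trimethoxy-3-(trimethylsilyloxy)hept-2-enoate (diastereomer mixture, formed in the flask in step 4) | CCCCCCCCCCCCCCCCCCCCCCOC(=O)C=C(O[Si](C)(C)C)C(OCc1ccccc1)C(OC)CC(OC)OC | intermediate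
8 | docosyl 3-(benzyloxy)-4,6-dimethoxy-2-oxocyclohexane-1-carboxylate (diastereomer mixture, formed in the flask in step 4) | CCCCCCCCCCCCCCCCCCCCCCOC(=O)C1C(OC)CC(OC)C(OCc2ccccc2)C1=O | intermediate
9 | docosyl 3-(benzyloxy)-2-hydroxybenzoate | CCCCCCCCCCCCCCCCCCCCCCOC(=O)c1cccc(OCc2ccccc2)c1O | intermediate
10 | Gentiside J, docosyl 2,3-dihydroxybenzoate (achiral) | CCCCCCCCCCCCCCCCCCCCCCOC(=O)c1cccc(O)c1O | target

**Step count**

Total steps: 5. Longest linear sequence: 5 (1 or 2 → 3 → 4 → 5 → 9 → 10).

**Steps most likely to fail**

Step 4. Intermolecular oligomerisation of the oxocarbenium and enol ether intermediates may outrun ring closure. Protodesilylation of the waxy diene, which cannot be distilled, and its limited solubility at −78 °C would make this worse. The fallback sets out from 1 and returns at 9; it runs the same ring construction on the short-chain ester and attaches the C22 chain afterwards.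
- Compound 1 would be silylated (TMSCl, Et3N) to ethyl 4-(benzyloxy)-3-(trimethylsilyloxy)but-2-enoate F1.
- LDA then TMSCl would convert this to 4-(benzyloxy)-1-ethoxy-1,3-bis(trimethylsilyloxy)buta-1,3-diene F2, which should be purifiable by bulb-to-bulb distillation.
- Cyclocondensation with 6 under catalytic TMSOTf should give ethyl 3-(benzyloxy)-2-hydroxybenzoate F3.
- Saponification (NaOH, MeOH–H2O, reflux, then HCl) would give 3-(benzyloxy)-2-hydroxybenzoic acid F4.
- Mitsunobu esterification of this acid with 2 (PPh3, DIAD, THF, 0 → 20 °C) should give 9, because only the carboxylic acid is acidic enough to be alkylated.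

Step 3. The amide base may metalate the benzylic O–CH2 group (with Wittig-type rearrangement) or attack silicon instead of removing the γ-proton, and the ketene acetal silyl group may be lost hydrolytically during isolation. The fallback sets out from 2 and returns at 10; it replaces the benzyl ether by a methyl ether, which has no benzylic C–H, and changes the final deprotection.
- DMAP-catalysed transesterification of commercial methyl 4-methoxy-3-oxobutanoate with 2 would give docosyl 4-methoxy-3-oxobutanoate F5.
- TMSCl/Et3N would give docosyl 4-methoxy-3-(trimethylsilyloxy)but-2-enoate F6.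
- LDA then TMSCl would give 1-(docosyloxy)-4-methoxy-1,3-bis(trimethylsilyloxy)buta-1,3-diene F7.
- Cyclocondensation with 6 under catalytic TMSOTf should give docosyl 2-hydroxy-3-methoxybenzoate F8.
- Cleavage of the aryl methyl ether with BBr3 (CH2Cl2, −78 → 0 °C) should give 10.

Step 1. Ester exchange may stop short at equilibrium, and the 4-alkoxyacetoacetate may self-condense thermally through acylketene dimerisation, leaving docosanol that is hard to separate from the equally lipophilic product. The fallback sets out from 2 and returns at 3; it builds the β-keto ester irreversibly instead of by equilibrium exchange.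
- Commercial (benzyloxy)acetyl chloride would acylate Meldrum's acid (pyridine, CH2Cl2, 0 °C) to 5-[2-(benzyloxy)-1-hydroxyethylidene]-2,2-dimethyl-1,3-dioxane-4,6-dione F9.
- Heating this with 2 in toluene at reflux should give 3 by acylketene formation and capture by the alcohol.

**Further compounds**

F1 | step 4 | ethyl 4-(benzyloxy)-3-(trimethylsilyloxy)but-2-enoate | CCOC(=O)C=C(O[Si](C)(C)C)COCc1ccccc1
F2 | step 4 | 4-(benzyloxy)-1-ethoxy-1,3-bis(trimethylsilyloxy)buta-1,3-diene | CCOC(O[Si](C)(C)C)=CC(O[Si](C)(C)C)=COCc1ccccc1
F3 | step 4 | ethyl 3-(benzyloxy)-2-hydroxybenzoate | CCOC(=O)c1cccc(OCc2ccccc2)c1O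
F4 | step 4 | 3-(benzyloxy)-2-hydroxybenzoic acid | OC(=O)c1cccc(OCc2ccccc2)c1O
F5 | step 3 | docosyl 4-methoxy-3-oxobutanoate | CCCCCCCCCCCCCCCCCCCCCCOC(=O)CC(=O)COC
F6 | step 3 | docosyl 4-methoxy-3-(trimethylsilyloxy)but-2-enoate | CCCCCCCCCCCCCCCCCCCCCCOC(=O)C=C(O[Si](C)(C)C)COC
F7 | step 3 | 1-(docosyloxy)-4-methoxy-1,3-bis(trimethylsilyloxy)buta-1,3-diene | CCCCCCCCCCCCCCCCCCCCCCOC(O[Si](C)(C)C)=CC(O[Si](C)(C)C)=COC
F8 | step 3 | docosyl 2-hydroxy-3-methoxybenzoate | CCCCCCCCCCCCCCCCCCCCCCOC(=O)c1cccc(OC)c1O
F9 | step 1 | 5-[2-(benzyloxy)-1-hydroxyethylidene]-2,2-dimethyl-1,3-dioxane-4,6-dione | CC1(C)OC(=O)C(=C(O)COCc2ccccc2)C(=O)O1
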